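**Strategy.** The plan rests on breaking the C3–C4 bond of the butenolide. C4 is the benzylic carbon of ring B and lies β to the lactone oxygen O1 through the quaternary C5, so a diazoacetate on the C5 oxygen places a rhodium carbenoid in a 1,5-relationship to that C–H bond. One operation forges C3–C4 and closes the lactone ring (O1, C2, C3, C4, C5) with C5 (S) untouched. The precursor is the diazoacetate of a tertiary α-hydroxy ester carrying both arylmethyl groups, made by self-regeneration of the stereocentre of (R)-4-hydroxyphenyllactic acid; ring A is an electron-poor aryl tert-butyl carbonate, ring B an electron-rich bis-MOM ether.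

Key step: step 14

Remark: lactone atoms are numbered O1, C2 (carbonyl), C3, C4 (bears ring B, the 3,4-dioxygenated 5-prenylphenyl ring), C5 (quaternary; bears CO2Me and the ring A benzyl group, ring A being the 4-oxygenated 3-prenylphenyl ring), with prenyl = 3-methylbut-2-en-1-yl; (R)-4-hydroxyphenyllactic acid is the correct enantiomer, because the ring B benzyl group enters where the α-hydrogen was and outranks the ring A benzyl group, so the descriptor becomes S without inversion; the ring A phenol is carried as a tert-butyl carbonate (no enolisable hydrogen, acid-labile) so that all aryl protecting groups leave in one acidic step and the finished enol lactone never meets base.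

Step 1
Reactants: 1 3-bromo-4,5-dihydroxybenzaldehyde
Product: 2 3-bromo-4,5-bis(methoxymethoxy)benzaldehyde
Conditions: MOMCl (2.5 equiv), K2CO3, acetone, 0 °C → reflux
Reagents that add atoms: chloromethyl methyl ether, COCCl
Why: Williamson-type O-alkylation of both catechol oxygens by the reactive α-chloro ether gives base-stable acetals that survive the coupling, hydride, enolate and methoxide steps ahead.

Step 2
Reactants: 2 3-bromo-4,5-bis(methoxymethoxy)benzaldehyde; 3 tributyl(3-methylbut-2-en-1-yl)stannane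
Product: 4 3,4-bis(methoxymethoxy)-5-(3-methylbut-2-en-1-yl)benzaldehyde
Conditions: Pd(PPh3)4 (5 mol %), DMF (degassed), 100 °C
Reagents that add atoms: none
Why: Stille coupling, in which zerovalent palladium adds to the aryl bromide, the allylic stannane transmetalates and reductive elimination at the less substituted allyl terminus should give the linear prenyl arene under base-free conditions that leave the aldehyde and acetals alone.

Step 3
Reactants: 4 3,4-bis(methoxymethoxy)-5-(3-methylbut-2-en-1-yl)benzaldehyde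
Product: 5 [3,4-bis(methoxymethoxy)-5-(3-methylbut-2-en-1-yl)phenyl]methanol
Conditions: NaBH4, MeOH, 0 °C
Reagents that add atoms: none
Why: Borohydride reduction of the aldehyde to the benzylic alcohol; MOM acetals and the trisubstituted alkene are inert to NaBH4.

Step 4
Reactants: 5 [3,4-bis(methoxymethoxy)-5-(3-methylbut-2-en-1-yl)phenyl]methanol
Product: 6 5-(bromomethyl)-1,2-bis(methoxymethoxy)-3-(3-methylbut-2-en-1-yl)benzene
Conditions: CBr4, PPh3, CH2Cl2, 0 °C; used at once
Reagents that add atoms: carbon tetrabromide, BrC(Br)(Br)Br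
Why: Appel reaction, in which the hydroxyl is activated on phosphorus and displaced by bromide at the primary benzylic carbon under neutral conditions that spare the acetals and the prenyl group.

Step 5
Reactants: 7 (R)-3-(4-hydroxyphenyl)lactic acid; 8 pivalaldehyde
Product: 9 (2R,5R)-2-tert-butyl-5-(4-hydroxybenzyl)-1,3-dioxolan-4-one (cis)
Conditions: TsOH·H2O (cat.), H2SO4 (cat.), pentane, reflux, Dean–Stark; crystallisation
Reagents that add atoms: none
Why: Acid-catalysed acetalisation of the α-hydroxy acid with removal of water, in which the equilibrating conditions should favour the cis-2,5-disubstituted ring, so that the new acetal centre C2 (R) is set by the existing C5 centre under thermodynamic control and crystallisation removes the trans isomer, whose presence would erode the enantiomeric purity after step 9.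

Step 6
Reactants: 9 (2R,5R)-2-tert-butyl-5-(4-hydroxybenzyl)-1,3-dioxolan-4-one
Product: 10 (2R,5R)-5-(3-bromo-4-hydroxybenzyl)-2-tert-butyl-1,3-dioxolan-4-one
Conditions: NBS (1.0 equiv), MeCN, 0 °C, dark
Reagents that add atoms: N-bromosuccinimide, O=C1CCC(=O)N1Br
Why: Electrophilic aromatic bromination, which with the para position blocked should place one bromine ortho to the phenol, while the masked hydroxy acid and both stereocentres are not involved.

Step 7
Reactants: 10 (2R,5R)-5-(3-bromo-4-hydroxybenzyl)-2-tert-butyl-1,3-dioxolan-4-one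
Product: 11 (2R,5R)-5-[3-bromo-4-(tert-butyldimethylsilyloxy)benzyl]-2-tert-butyl-1,3-dioxolan-4-one
Conditions: TBSCl, imidazole, DMF, rt
Reagents that add atoms: tert-butyldimethylsilyl chloride, CC(C)(C)[Si](C)(C)Cl
Why: Imidazole-promoted silylation masks the only acidic proton before the enolate step, and an aryl silyl ether is chosen because the methoxide of step 10 will remove it again without an extra operation.

Step 8
Reactants: 11 (2R,5R)-5-[3-bromo-4-(tert-butyldimethylsilyloxy)benzyl]-2-tert-butyl-1,3-dioxolan-4-one; 3 tributyl(3-methylbut-2-en-1-yl)stannane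
Product: 12 (2R,5R)-2-tert-butyl-5-[4-(tert-butyldimethylsilyloxy)-3-(3-methylbut-2-en-1-yl)benzyl]-1,3-dioxolan-4-one
Conditions: Pd(PPh3)4 (10 mol %), DMF (degassed), 90–100 °C
Reagents that add atoms: none
Why: Stille coupling as in step 2, whose neutral conditions tolerate the base-sensitive dioxolanone and the aryl silyl ether and do not touch the two stereocentres.

Step 9
Reactants: 12 (2R,5R)-2-tert-butyl-5-[4-(tert-butyldimethylsilyloxy)-3-(3-methylbut-2-en-1-yl)benzyl]-1,3-dioxolan-4-one; 6 5-(bromomethyl)-1,2-bis(methoxymethoxy)-3-(3-methylbut-2-en-1-yl)benzene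
Product: 14 (2R,5S)-5-[3,4-bis(methoxymethoxy)-5-(3-methylbut-2-en-1-yl)benzyl]-2-tert-butyl-5-[4-(tert-butyldimethylsilyloxy)-3-(3-methylbut-2-en-1-yl)benzyl]-1,3-dioxolan-4-one, via lithium enolate 13 (not isolated)
Conditions: LiN(i-Pr)2 (1.1 equiv), THF, −78 °C; then 6, −78 → −30 °C
Reagents that add atoms: none
Why: Enolate alkylation with self-regeneration of the stereocentre, in which deprotonation flattens C5, the tert-butyl group on C2 shields one face and the reactive benzylic bromide should enter trans to it, in the place the hydrogen had, which sets the quaternary C5 as S.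

Step 10
Reactants: 14 (2R,5S)-dibenzylated dioxolanone
Product: 15 methyl (2S)-3-[3,4-bis(methoxymethoxy)-5-(3-methylbut-2-en-1-yl)phenyl]-2-hydroxy-2-[4-hydroxy-3-(3-methylbut-2-en-1-yl)benzyl]propanoate
Conditions: NaOMe (3 equiv), MeOH–THF, 0 °C → rt; aq. NH4Cl
Reagents that add atoms: sodium methoxide in methanol, [Na+].[O-]C
Why: Methoxide transesterification opens the acylal-type lactone to the methyl ester with loss of pivalaldehyde and the same reagent cleaves the aryl silyl ether, while the quaternary centre cannot epimerise and the MOM ethers are stable to base.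

Step 11
Reactants: 15 methyl (2S)-2-hydroxy ester with free ring A phenol
Product: 16 methyl (2S)-3-[3,4-bis(methoxymethoxy)-5-(3-methylbut-2-en-1-yl)phenyl]-2-[4-(tert-butoxycarbonyloxy)-3-(3-methylbut-2-en-1-yl)benzyl]-2-hydroxypropanoate
Conditions: Boc2O (1.05 equiv), DMAP (5 mol %), MeCN, 0 °C → rt
Reagents that add atoms: di-tert-butyl dicarbonate, CC(C)(C)OC(=O)OC(=O)OC(C)(C)C
Why: DMAP-catalysed acylation should be selective for the phenol over the hindered tertiary alcohol, and the resulting carbonate lowers the electron density of ring A, has no enolisable hydrogen for step 15 and is acid-labile like the MOM groups.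

Step 12
Reactants: 16 methyl (2S)-2-hydroxy ester with ring A tert-butyl carbonate
Product: 17 methyl (2S)-3-[3,4-bis(methoxymethoxy)-5-(3-methylbut-2-en-1-yl)phenyl]-2-(bromoacetoxy)-2-[4-(tert-butoxycarbonyloxy)-3-(3-methylbut-2-en-1-yl)benzyl]propanoate
Conditions: BrCH2COBr (3 equiv), 2,6-lutidine (4 equiv), CH2Cl2, 0 °C → rt
Reagents that add atoms: bromoacetyl bromide, BrCC(Br)=O
Why: O-Acylation of the tertiary alcohol with a small and very reactive acyl bromide should overcome the hindrance of the α,α-dibenzyl carbinol, and the hindered non-nucleophilic base is not alkylated by the bromoacetate and does not attack the carbonate.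

Step 13
Reactants: 17 methyl (2S)-2-(bromoacetoxy) ester
Product: 18 methyl (2S)-3-[3,4-bis(methoxymethoxy)-5-(3-methylbut-2-en-1-yl)phenyl]-2-[4-(tert-butoxycarbonyloxy)-3-(3-methylbut-2-en-1-yl)benzyl]-2-(diazoacetoxy)propanoate
Conditions: TsNHNHTs (2 equiv), DBU (5 equiv), THF, 0 °C, 15 min
Reagents that add atoms: N,N′-ditosylhydrazine, Cc1ccc(cc1)S(=O)(=O)NNS(=O)(=O)c1ccc(C)cc1
Why: Diazo synthesis from a bromoacetate, in which the hydrazide nitrogen displaces bromide at the unhindered CH2 and DBU then expels two sulfinate ions, a sequence fast enough at 0 °C to spare the aryl carbonate and both esters.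

Step 14
Reactants: 18 methyl (2S)-2-(diazoacetoxy) ester
Product: 20 methyl (5S)-4-[3,4-bis(methoxymethoxy)-5-(3-methylbut-2-en-1-yl)phenyl]-5-[4-(tert-butoxycarbonyloxy)-3-(3-methylbut-2-en-1-yl)benzyl]-2-oxooxolane-5-carboxylate (C4 epimers), via rhodium carbenoid 19 (not isolated)
Conditions: Rh2(NHCOCH3)4 (2 mol %), CH2Cl2, reflux; 18 added by syringe pump over 8 h, final 0.01 M
Reagents that add atoms: none
Why: Rh2(NHCOCH3)4 takes up the diazo carbon with loss of N2, and the electrophilic carbenoid carbon (C3) inserts into a ring B benzylic C–H bond through a concerted, hydride-transfer-like three-centre transition state, forming C3–C4. The closest known reaction type is the dirhodium carboxamidate-catalysed intramolecular C–H insertion of alkyl diazoacetates into benzylic C–H bonds that gives β-aryl-γ-butyrolactones. The lactone ring (O1, C2, C3, C4, C5) closes in the favoured 1,5-insertion mode through a five-membered cyclic transition state. The new C4 centre is under no useful control and should form as an epimer mixture, which is harmless because C4 becomes the sp2 enol carbon in step 16, while C5 is not touched. The step needs insertion at the ring B rather than the ring A CH2 (which would exchange the rings) and C–H insertion rather than alkene addition, arene cycloaddition or carbene dimerisation: the para-alkoxy group makes the ring B C–H the better hydride donor and the carbonate makes the ring A C–H the poorer one, the meta-placed prenyl groups can only be reached through strained bridged medium rings, and the electron-rich acetamidate ligands together with slow addition at high dilution favour the selective intramolecular insertion.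

Step 15
Reactants: 20 saturated lactone (C4 epimers)
Product: 22 methyl (5S)-4-[3,4-bis(methoxymethoxy)-5-(3-methylbut-2-en-1-yl)phenyl]-5-[4-(tert-butoxycarbonyloxy)-3-(3-methylbut-2-en-1-yl)benzyl]-3-hydroxy-2-oxooxolane-5-carboxylate (diastereomer mixture at C3 and C4), via potassium enolate 21 (not isolated)
Conditions: KN(SiMe3)2 (1.15 equiv), THF, −78 °C; then 2-(phenylsulfonyl)-3-phenyloxaziridine, −78 °C; aq. NH4Cl
Reagents that add atoms: 2-(phenylsulfonyl)-3-phenyloxaziridine, O=S(=O)(c1ccccc1)N1OC1c1ccccc1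
Why: Enolate hydroxylation, in which the base removes a C3 proton (the only enolisable position, since the C5 ester and the carbonate have no α-hydrogen) and the N-sulfonyloxaziridine transfers oxygen to the enolate carbon; the configuration of the new C3 centre does not matter because it is oxidised in step 16.

Step 16
Reactants: 22 3-hydroxy lactone
Product: 24 methyl (5S)-4-[3,4-bis(methoxymethoxy)-5-(3-methylbut-2-en-1-yl)phenyl]-5-[4-(tert-butoxycarbonyloxy)-3-(3-methylbut-2-en-1-yl)benzyl]-3-hydroxy-2-oxo-2,5-dihydrofuran-5-carboxylate, via keto lactone 23 (not isolated)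
Conditions: Dess–Martin periodinane (1.2 equiv), CH2Cl2, 0 °C → rt
Reagents that add atoms: none
Why: Dess–Martin oxidation of the secondary alcohol gives the 2,3-dioxo lactone, which should tautomerise at once to the 3-hydroxybutenolide because the enol double bond is conjugated with ring B and the lactone carbonyl, erasing the C3 and C4 centres and leaving C5 (S) unchanged.

Step 17
Reactants: 24 protected 3-hydroxybutenolide
Product: 25 methyl (5S)-4-[3,4-dihydroxy-5-(3-methylbut-2-en-1-yl)phenyl]-3-hydroxy-5-[4-hydroxy-3-(3-methylbut-2-en-1-yl)benzyl]-2-oxo-2,5-dihydrofuran-5-carboxylate (CNP0460191.1)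
Conditions: HCl (3 M in MeOH), 0 °C → rt, argon; stopped at full conversion
Reagents that add atoms: none
Why: Acid-catalysed solvolysis, in which both MOM acetals are exchanged to dimethoxymethane and the tert-butyl carbonate fragments to CO2 and isobutene, should be much faster than protonation of the prenyl double bonds at or below room temperature, and the methyl ester is unchanged in methanol.

**Compound list**

1 | 3-bromo-4,5-dihydroxybenzaldehyde | O=Cc1cc(O)c(O)c(Br)c1 | starting material
2 | 3-bromo-4,5-bis(methoxymethoxy)benzaldehyde | O=Cc1cc(OCOC)c(OCOC)c(Br)c1 | intermediate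
3 | tributyl(3-methylbut-2-en-1-yl)stannane | CCCC[Sn](CCCC)(CCCC)CC=C(C)C | starting material
4 | 3,4-bis(methoxymethoxy)-5-(3-methylbut-2-en-1-yl)benzaldehyde | O=Cc1cc(OCOC)c(OCOC)c(CC=C(C)C)c1 | intermediate
5 | [3,4-bis(methoxymethoxy)-5-(3-methylbut-2-en-1-yl)phenyl]methanol | OCc1cc(OCOC)c(OCOC)c(CC=C(C)C)c1 | intermediate
6 | 5-(bromomethyl)-1,2-bis(methoxymethoxy)-3-(3-methylbut-2-en-1-yl)benzene | BrCc1cc(OCOC)c(OCOC)c(CC=C(C)C)c1 | intermediate
7 | (R)-3-(4-hydroxyphenyl)lactic acid | O=C(O)[C@H](O)Cc1ccc(O)cc1 | starting material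
8 | pivalaldehyde | CC(C)(C)C=O | starting material
9 | (2R,5R)-2-tert-butyl-5-(4-hydroxybenzyl)-1,3-dioxolan-4-one | O=C1O[C@H](C(C)(C)C)O[C@@H]1Cc1ccc(O)cc1 | intermediate
10 | (2R,5R)-5-(3-bromo-4-hydroxybenzyl)-2-tert-butyl-1,3-dioxolan-4-one | O=C1O[C@H](C(C)(C)C)O[C@@H]1Cc1ccc(O)c(Br)c1 | intermediate
11 | (2R,5R)-5-[3-bromo-4-(tert-butyldimethylsilyloxy)benzyl]-2-tert-butyl-1,3-dioxolan-4-one | O=C1O[C@H](C(C)(C)C)O[C@@H]1Cc1ccc(O[Si](C)(C)C(C)(C)C)c(Br)c1 | intermediate
12 | (2R,5R)-2-tert-butyl-5-[4-(tert-butyldimethylsilyloxy)-3-(3-methylbut-2-en-1-yl)benzyl]-1,3-dioxolan-4-one | O=C1O[C@H](C(C)(C)C)O[C@@H]1Cc1ccc(O[Si](C)(C)C(C)(C)C)c(CC=C(C)C)c1 | intermediate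
13 | lithium enolate of 12, C2 (R) retained (formed in the flask, not isolated) | [Li+].[O-]C1=C(Cc2ccc(O[Si](C)(C)C(C)(C)C)c(CC=C(C)C)c2)O[C@@H](C(C)(C)C)O1 | intermediate
14 | (2R,5S)-5-[3,4-bis(methoxymethoxy)-5-(3-methylbut-2-en-1-yl)benzyl]-2-tert-butyl-5-[4-(tert-butyldimethylsilyloxy)-3-(3-methylbut-2-en-1-yl)benzyl]-1,3-dioxolan-4-one | O=C1O[C@H](C(C)(C)C)O[C@]1(Cc2cc(OCOC)c(OCOC)c(CC=C(C)C)c2)Cc2ccc(O[Si](C)(C)C(C)(C)C)c(CC=C(C)C)c2 | intermediate
15 | methyl (2S)-3-[3,4-bis(methoxymethoxy)-5-(3-methylbut-2-en-1-yl)phenyl]-2-hydroxy-2-[4-hydroxy-3-(3-methylbut-2-en-1-yl)benzyl]propanoate | COC(=O)[C@@](Cc1cc(OCOC)c(OCOC)c(CC=C(C)C)c1)(Cc1ccc(O)c(CC=C(C)C)c1)O | intermediate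
16 | methyl (2S)-3-[3,4-bis(methoxymethoxy)-5-(3-methylbut-2-en-1-yl)phenyl]-2-[4-(tert-butoxycarbonyloxy)-3-(3-methylbut-2-en-1-yl)benzyl]-2-hydroxypropanoate | COC(=O)[C@@](Cc1cc(OCOC)c(OCOC)c(CC=C(C)C)c1)(Cc1ccc(OC(=O)OC(C)(C)C)c(CC=C(C)C)c1)O | intermediate
17 | methyl (2S)-3-[3,4-bis(methoxymethoxy)-5-(3-methylbut-2-en-1-yl)phenyl]-2-(bromoacetoxy)-2-[4-(tert-butoxycarbonyloxy)-3-(3-methylbut-2-en-1-yl)benzyl]propanoate | COC(=O)[C@@](Cc1cc(OCOC)c(OCOC)c(CC=C(C)C)c1)(Cc1ccc(OC(=O)OC(C)(C)C)c(CC=C(C)C)c1)OC(=O)CBr | intermediate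
18 | methyl (2S)-3-[3,4-bis(methoxymethoxy)-5-(3-methylbut-2-en-1-yl)phenyl]-2-[4-(tert-butoxycarbonyloxy)-3-(3-methylbut-2-en-1-yl)benzyl]-2-(diazoacetoxy)propanoate | COC(=O)[C@@](Cc1cc(OCOC)c(OCOC)c(CC=C(C)C)c1)(Cc1ccc(OC(=O)OC(C)(C)C)c(CC=C(C)C)c1)OC(=O)C=[N+]=[N-] | intermediate
19 | rhodium carbenoid from 18 (carbene carbon on one rhodium of the Rh2(NHCOCH3)4 core, written as [Rh]; formed in the flask, not isolated) | COC(=O)[C@@](Cc1cc(OCOC)c(OCOC)c(CC=C(C)C)c1)(Cc1ccc(OC(=O)OC(C)(C)C)c(CC=C(C)C)c1)OC(=O)C=[Rh] | intermediate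
20 | methyl (5S)-4-[3,4-bis(methoxymethoxy)-5-(3-methylbut-2-en-1-yl)phenyl]-5-[4-(tert-butoxycarbonyloxy)-3-(3-methylbut-2-en-1-yl)benzyl]-2-oxooxolane-5-carboxylate (C4 epimers) | COC(=O)[C@@]1(Cc2ccc(OC(=O)OC(C)(C)C)c(CC=C(C)C)c2)OC(=O)CC1c1cc(OCOC)c(OCOC)c(CC=C(C)C)c1 | intermediate
21 | potassium enolate of 20 at C2–C3 (formed in the flask, not isolated) | COC(=O)[C@@]1(Cc2ccc(OC(=O)OC(C)(C)C)c(CC=C(C)C)c2)OC([O-])=CC1c1cc(OCOC)c(OCOC)c(CC=C(C)C)c1.[K+] | intermediate
22 | methyl (5S)-4-[3,4-bis(methoxymethoxy)-5-(3-methylbut-2-en-1-yl)phenyl]-5-[4-(tert-butoxycarbonyloxy)-3-(3-methylbut-2-en-1-yl)benzyl]-3-hydroxy-2-oxooxolane-5-carboxylate (mixture at C3 and C4) | COC(=O)[C@@]1(Cc2ccc(OC(=O)OC(C)(C)C)c(CC=C(C)C)c2)OC(=O)C(O)C1c1cc(OCOC)c(OCOC)c(CC=C(C)C)c1 | intermediate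
23 | methyl (5S)-4-[3,4-bis(methoxymethoxy)-5-(3-methylbut-2-en-1-yl)phenyl]-5-[4-(tert-butoxycarbonyloxy)-3-(3-methylbut-2-en-1-yl)benzyl]-2,3-dioxooxolane-5-carboxylate (keto tautomer, not isolated) | COC(=O)[C@@]1(Cc2ccc(OC(=O)OC(C)(C)C)c(CC=C(C)C)c2)OC(=O)C(=O)C1c1cc(OCOC)c(OCOC)c(CC=C(C)C)c1 | intermediate
24 | methyl (5S)-4-[3,4-bis(methoxymethoxy)-5-(3-methylbut-2-en-1-yl)phenyl]-5-[4-(tert-butoxycarbonyloxy)-3-(3-methylbut-2-en-1-yl)benzyl]-3-hydroxy-2-oxo-2,5-dihydrofuran-5-carboxylate | COC(=O)[C@@]1(Cc2ccc(OC(=O)OC(C)(C)C)c(CC=C(C)C)c2)OC(=O)C(O)=C1c1cc(OCOC)c(OCOC)c(CC=C(C)C)c1 | intermediate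
25 | methyl (5S)-4-[3,4-dihydroxy-5-(3-methylbut-2-en-1-yl)phenyl]-3-hydroxy-5-[4-hydroxy-3-(3-methylbut-2-en-1-yl)benzyl]-2-oxo-2,5-dihydrofuran-5-carboxylate (CNP0460191.1) | COC(=O)[C@@]1(Cc2ccc(O)c(CC=C(C)C)c2)OC(=O)C(O)=C1c1cc(O)c(O)c(CC=C(C)C)c1 | target

**Step count.** Total: 17 steps. Longest linear sequence: 13 steps (steps 5–17 from 7; the ring B branch, steps 1–4, joins at step 9 and is equally long).

**Steps most likely to fail**

Step 14. The carbenoid may insert into the ring A benzylic C–H (which exchanges the two rings), add to a prenyl double bond or dimerise, because the electronic bias between the two benzylic positions is only moderate. Fallback: the C5–C4–C3–C2 chain would be built by conjugate addition instead, setting out from aldehyde 4 and dioxolanone 12. Wittig olefination of 4 with methyl (triphenylphosphoranylidene)acetate (toluene, 80 °C) would give methyl (E)-3-[3,4-bis(methoxymethoxy)-5-(3-methylbut-2-en-1-yl)phenyl]acrylate F1. The lithium enolate 13, made from 12 as in step 9, would add to F1 in a Michael addition trans to the tert-butyl group (THF, −78 → −30 °C) to give the dioxolanone Michael adduct F2, which carries C4 with ring B and the C3–C2 ester arm on the quaternary C5. NaOMe in MeOH would then open the acetal, remove the silyl group and let the tertiary alkoxide close onto the side-chain ester (mild acid work-up) to give the phenolic γ-lactone F3. Boc2O with catalytic DMAP converts F3 into lactone 20, where the route is rejoined.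

Step 12. Acylation of the crowded tertiary hydroxyl may stall, or the bromoacetate may be consumed by the base. Fallback: acylation through a neutral acylketene followed by diazo transfer, setting out from 15. Heating 15 with 2,2,6-trimethyl-4H-1,3-dioxin-4-one (xylene, 130 °C) generates acetylketene, which adds to hindered alcohols without base and would give the bis(acetoacetate) F4 (phenol and tertiary alcohol both acylated). Diazo transfer with 4-acetamidobenzenesulfonyl azide and Et3N (MeCN, rt) would give the bis(2-diazoacetoacetate) F5. Pyrrolidine (MeCN, rt) would then remove the acetyl group of the tertiary ester and cleave the aryl ester completely, leaving the phenolic diazoacetate F6. Boc2O with catalytic DMAP converts F6 into diazoacetate 18, where the route is rejoined.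

Step 17. Acid may cyclise a prenyl group onto its neighbouring phenol or add HCl or methanol across the double bonds before the carbonate has fully fragmented. Fallback: a proton-free, two-stage protecting-group exchange, setting out from 24. Pyrrolidine (THF, 0 °C) would cleave the aryl tert-butyl carbonate by aminolysis to give the ring A phenol F7 with the MOM groups intact. TMSOTf with 2,2′-bipyridyl (CH2Cl2, 0 °C → rt) would then convert the two aryl MOM ethers into aryl silyl ethers and silylate the free hydroxyls, giving the tetrakis(trimethylsilyl) ether F8. Water (or KHF2 in MeOH) at rt hydrolyses F8 to the target 25.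

**Further compounds**

F1 | step 14 | methyl (E)-3-[3,4-bis(methoxymethoxy)-5-(3-methylbut-2-en-1-yl)phenyl]acrylate | COC(=O)/C=C/c1cc(OCOC)c(OCOC)c(CC=C(C)C)c1
F2 | step 14 | (2R,5S)-dioxolanone Michael adduct: 12 carrying on C5 the CH(ring B aryl)CH2CO2Me chain trans to tert-butyl (mixture at the benzylic carbon) | O=C1O[C@H](C(C)(C)C)O[C@]1(C(CC(=O)OC)c2cc(OCOC)c(OCOC)c(CC=C(C)C)c2)Cc2ccc(O[Si](C)(C)C(C)(C)C)c(CC=C(C)C)c2
F3 | step 14 | methyl (5S)-4-[3,4-bis(methoxymethoxy)-5-(3-methylbut-2-en-1-yl)phenyl]-5-[4-hydroxy-3-(3-methylbut-2-en-1-yl)benzyl]-2-oxooxolane-5-carboxylate (C4 epimers) | COC(=O)[C@@]1(Cc2ccc(O)c(CC=C(C)C)c2)OC(=O)CC1c1cc(OCOC)c(OCOC)c(CC=C(C)C)c1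
F4 | step 12 | bis(acetoacetate) of 15 (aryl and tertiary esters), (2S) | COC(=O)[C@@](Cc1cc(OCOC)c(OCOC)c(CC=C(C)C)c1)(Cc1ccc(OC(=O)CC(C)=O)c(CC=C(C)C)c1)OC(=O)CC(C)=O
F5 | step 12 | bis(2-diazoacetoacetate) of 15, (2S) | COC(=O)[C@@](Cc1cc(OCOC)c(OCOC)c(CC=C(C)C)c1)(Cc1ccc(OC(=O)C(=[N+]=[N-])C(C)=O)c(CC=C(C)C)c1)OC(=O)C(=[N+]=[N-])C(C)=O
F6 | step 12 | methyl (2S)-3-[3,4-bis(methoxymethoxy)-5-(3-methylbut-2-en-1-yl)phenyl]-2-(diazoacetoxy)-2-[4-hydroxy-3-(3-methylbut-2-en-1-yl)benzyl]propanoate | COC(=O)[C@@](Cc1cc(OCOC)c(OCOC)c(CC=C(C)C)c1)(Cc1ccc(O)c(CC=C(C)C)c1)OC(=O)C=[N+]=[N-]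
F7 | step 17 | methyl (5S)-4-[3,4-bis(methoxymethoxy)-5-(3-methylbut-2-en-1-yl)phenyl]-3-hydroxy-5-[4-hydroxy-3-(3-methylbut-2-en-1-yl)benzyl]-2-oxo-2,5-dihydrofuran-5-carboxylate | COC(=O)[C@@]1(Cc2ccc(O)c(CC=C(C)C)c2)OC(=O)C(O)=C1c1cc(OCOC)c(OCOC)c(CC=C(C)C)c1
F8 | step 17 | tetrakis(trimethylsilyl) ether of 25 (three aryl oxygens and the enol oxygen silylated), (5S) | COC(=O)[C@@]1(Cc2ccc(O[Si](C)(C)C)c(CC=C(C)C)c2)OC(=O)C(O[Si](C)(C)C)=C1c1cc(O[Si](C)(C)C)c(O[Si](C)(C)C)c(CC=C(C)C)c1
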